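A turnover is the unit to count here: one pass of the catalyst through catalyst intermediate B, which makes one second substrate into second product.

starting material 0.10 M; second substrate 0.200 M; free catalyst 2.5 mM; impurity 1.2 mM

    catalyst intermediate B → free catalyst + second product (k1 = 9.2 s⁻¹)
    starting material → uncatalysed product (k2 = 0.018 s⁻¹)
    starting material + free catalyst ⇌ catalyst intermediate A (K3 = 4.3 M⁻¹, k3 = 29 M⁻¹ s⁻¹)
    free catalyst + impurity → spent catalyst (k4 = 2300 M⁻¹ s⁻¹)
    catalyst intermediate A → free catalyst + target (k5 = 3.4 s⁻¹)
    second substrate + free catalyst ⇌ catalyst intermediate B (K6 = 1500 M⁻¹, k6 = 260 M⁻¹ s⁻¹)

- the form that holds most of the catalyst when 50 % of the starting material are converted (spent catalyst / catalyst intermediate A / catalyst intermediate B / free catalyst)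
- its share of the catalyst then

Minutes of a short meeting on this flask. Two chemists were present, and I did the reckoning.

My colleague opened with the impurity. She said that it and the second substrate draw on the same free catalyst, and that the impurity's rate constant is 8.85 times that of the second substrate. Each falls in step with its own constant, she argued, so with half of the second substrate left, the impurity stands at 0.217 % of its charge. I agreed, and noted that its charge of 1.2 mM is smaller than the catalyst charge of 2.5 mM. So 48.0 % of the catalyst ends as spent catalyst, and 1.30 mM stays active.

She asked how long that active part works. I answered by counting turnovers. Each active catalyst has 154 of them to make. Free catalyst enters catalyst intermediate B at 52 s⁻¹ with the charge, faster than B leaves at 9.2 s⁻¹, so with the second substrate near its charge I took B as the resting state and its exit as the pace. I proposed the burn time as an estimate: the turnovers per active catalyst divided by the exit constant of B. It comes to 16.7 s.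

She asked whether the burn ends before the conversion asked about. I said the uncatalysed step alone has a half-life of 38.5 s, and the burn time is shorter than that, though the catalysed route also shortens the half-life, by an amount I did not reckon. So, as an estimate, I set B aside and shared the active catalyst between free catalyst and catalyst intermediate A. At 0.0500 M of starting material, A per free catalyst is the binding rate over the two ways out of A, the fall back and the step to target. That gives 0.143. Free catalyst then holds 45.5 %, less than the spent catalyst. I committed to spent catalyst at 48.0 %.

The forecast also names spent catalyst, at 48 %, on the ground of “leaving 1.2 mM spent and 1.3 mM active”.

The simulation gives spent catalyst at 48.0 %, with free catalyst at 42.0 %, catalyst intermediate A at 6.00 % and catalyst intermediate B at 4.03 %.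

In this flask the burn time of 16.7 s is shorter than the 29.8 s that half conversion took, and catalyst intermediate B, which still held 37.5 % of the catalyst at 8.00 s, is down to 4.03 % at half conversion. In a second flask with twice the second substrate, the count gives a burn time of 33.4 s, so there the burn is of like size to the time half conversion took, 34.1 s, which is 1.15 times the time in the first flask.

The rate constants are invented; the run is a simulation.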